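All runs come from a simulation on assumed constants, and the scatter is random.

Hotter flasks hold less isomer per target than cooler ones: pooling the readings of each run, the ratio q = c(isomer)/c(target) is 0.498 in theta and zeta at 80 °C, but 0.333 in beta at 102 °C.

all flasks: free catalyst 0.2 mol%

| run | substrate | temperature | remark | time |
|---|---|---|---|---|
| theta | 0.24 M | 80 °C | run made earlier |  |
| beta | 0.27 M | 102 °C | run made earlier |  |
| zeta | 0.44 M | 80 °C | run made earlier |  |
| Sunday's | 0.40 M |  | at 70 °C throughout | 50 min |
| Saturday's | 0.20 M |  | at 70 °C until 25 min, from then on at 110 °C | 50 min |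

| run | time / min | target / % | isomer of the product / % |
|---|---|---|---|
| theta | 2.00 | 8 | 5 |
| theta | 5.00 | 20 | 7 |
| theta | 10.0 | 30 | 13 |
| theta | 15.0 | 38 | 20 |
| theta | 25.0 | 42 | 22 |
| beta | 0.667 | 11 | 5 |
| beta | 1.50 | 16 | 6 |
| beta | 3.00 | 22 | 7 |
| beta | 5.00 | 32 | 12 |
| beta | 8.00 | 39 | 10 |
| zeta | 5.00 | 21 | 12 |
| zeta | 10.0 | 31 | 14 |
| zeta | 12.0 | 33 | 19 |
| zeta | 20.0 | 38 | 20 |
| zeta | 25.0 | 46 | 21 |

(readings scatter by 2 percentage points)

- the analysis behind the earlier runs scatters by 2 percentage points, standard deviation
- on the list of suspects stand: catalyst intermediate B <-> free catalyst + target; catalyst intermediate A <-> catalyst intermediate B; substrate + free catalyst <-> catalyst intermediate A; target <-> isomer of the product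
- where the amount of substrate changes, what is given in equivalents or mol% on it follows

- the flask that ends with the higher share of target in all that became target or isomer of the product, or "neither" when 2 percentage points or less lies between them (Sunday's / Saturday's / neither)
- share of target in all that became target or isomer of the product, Sunday's
- share of target in all that became target or isomer of the product, Saturday's

Let me carry one number from those readings: the fall factor 0.669, the q at 102 °C divided by the q at 80 °C. To reach another temperature, I raise it to the power of that temperature's distance from 80 °C, measured in lengths of this step. My reckoning gives q = 0.598 at 70 °C and 0.288 at 110 °C, so the share of target, 1/(1+q), is 62.6% and 77.6%.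

Two people now argue over what q means. The first claims thermodynamic control: a flask shows the q of its present temperature. Her ground is that the listed route to the isomer runs through target, yet the first beta reading, at 0.667 min, already reads q = 0.455. So for her Saturday's ends at 77.6%. The forecast stands on her side, "so this interconversion must be fast" in its words, and gives 63% (58% to 68%) for Sunday's and 77% (72% to 82%) for Saturday's, a little under mine.

The second claims kinetic control: each portion keeps the q of the temperature at which it formed. Theta and zeta each held one temperature, where he expects a steady q as she does, so a steady q there does not part them. Saturday's changes temperature at 25 min, so he places it between 62.6% and 77.6%, the nearer to the first the less forms after the change.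

Saturday's ends at 79.8% and Sunday's at 61.5%, so Saturday's is higher.

    catalyst intermediate B ⇌ free catalyst + target (K = 0.0710 M, k = 120 min⁻¹, Ea = 81.0 kJ mol⁻¹, ΔH = −5.00 kJ mol⁻¹)
    catalyst intermediate A ⇌ catalyst intermediate B (K = 0.350, k = 190 min⁻¹, Ea = 69.0 kJ mol⁻¹, ΔH = −33.0 kJ mol⁻¹)
    substrate + free catalyst ⇌ catalyst intermediate A (K = 120 M⁻¹, k = 580 M⁻¹ min⁻¹, Ea = 61.0 kJ mol⁻¹, ΔH = 5.00 kJ mol⁻¹)
    target ⇌ isomer of the product (K = 0.630, k = 0.690 min⁻¹, Ea = 95.0 kJ mol⁻¹, ΔH = −25.0 kJ mol⁻¹)
    (constants at 70 °C)

Saturday's 79.8% is more than the top of the second man's range, 77.6%, and its final q is 0.252. The relaxation half-life of target and isomer, taken for this step alone in Sunday's, is 0.388 min, short against 50 min, so his view belongs to times of that order. The fall factor carries to Sunday's charge run at 95 °C: q = 0.379, a share of 72.5%, and that flask gives 74.2%.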